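A direct plan would build a six-membered carbocycle first and shrink it twice. The all-cis Diels–Alder anhydride A1 would be oxidised to the 1,2-dione and brominated twice to the meso dibromo-dione diacid A2. Two semibenzilic contractions with trifluoroethoxide would give the cyclobutane diacid diester A3, and both pyranones would be annulated last by a double vinylogous Claisen condensation and enol-lactonisation.
Its weakest steps would be:
- the one-pot double ring contraction of A2: a 6 → 5 → 4 cascade on an α,α'-dibromo-1,2-dione would be without precedent, would have to make the bond between the two quaternary carbons, and would compete with HBr loss and retro-Claisen cleavage;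
- the oxidation and double bromination leading to A2: both tertiary C–Br centres, on which all later stereochemistry rests, would be left to kinetic facial preference on an enolisable dione, after a diene synthesis and a cycloaddition whose CH(CH3) centres are built only to be erased;
- the final double acylation: a large excess of lithium dienolate would have to attack two neopentyl-type esters on adjacent quaternary carbons of the most precious intermediate, where the first keto-enolate could close onto the neighbouring ester instead.

**Plan of the new route**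
The cyclobutane is cut at C1–C2 and C3–C4 into two molecules of one achiral acid, (2E)-3-(4-methoxy-5-methyl-6-oxo-6H-pyran-2-yl)but-2-enoic acid.
The feature that allows this is the mirror plane through the midpoints of C1–C2 and C3–C4: each CH3 on C3/C4 is cis to the CO2H on the neighbouring C2/C1, which is the E geometry of the monomer written into the ring.
The pyranone arises first, from a linear 3,5-diketo ester (steps 1–3). The cyclobutane arises last, by a head-to-head, syn [2+2] photocycloaddition of two arms held on naphthalene-1,8-diol.
The 6-alkenyl-4-methoxy-2-pyranone chromophore absorbs at 365 nm; the 6-alkyl-pyranone of the product does not.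
No ring contraction, no C–Br stereocentre and no enolate chemistry on a late intermediate occur: one stereospecific cycloaddition of a precursor half the size of the product sets all four stereocentres and both quaternary carbons.

Key step: step 6

Remark: the target is meso, so only relative configuration has to be controlled; compounds 5 to 10 would be handled under amber light.

**Step 1**
Reactants: 1 methyl 2-methyl-3-oxobutanoate; 2 ethyl (2E)-3-methyl-4-oxobut-2-enoate
Product: 3 1-ethyl 8-methyl (2E)-4-hydroxy-3,7-dimethyl-6-oxooct-2-enedioate (mixture of diastereomers)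
Conditions: 1, NaH (1.1 equiv), THF, 0 °C; n-BuLi (1.05 equiv), 0 °C; 2 (0.9 equiv), −78 °C; 1 M HCl quench at −78 °C
Reagents that add atoms: none
Why: Dianion aldol addition of a β-keto ester (Huckin–Weiler dianion): the terminal CH2 carbanion should add 1,2 to the aldehyde of 2, its most electrophilic site, at −78 °C without touching the E-enoate, and the two new stereocentres (C4, C7) are of no consequence because both are erased in step 2.

**Step 2**
Reactants: 3 1-ethyl 8-methyl (2E)-4-hydroxy-3,7-dimethyl-6-oxooct-2-enedioate
Product: 5 ethyl (2E)-3-(4-hydroxy-5-methyl-6-oxo-6H-pyran-2-yl)but-2-enoate, via diketo diester 4 (not isolated)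
Conditions: Dess–Martin periodinane (1.3 equiv), CH2Cl2, 0 °C → rt; filter (SiO2), evaporate; DBU (1.5 equiv), PhMe, 60 °C; 1 M HCl
Reagents that add atoms: none
Why: Dess–Martin oxidation of the β-hydroxy ketone should give the enolised 3,5-diketo ester 4, whose DBU enolate closes the 4-hydroxy-2-pyranone by attack of the C4 enolate oxygen on the C8 methyl ester (6-exo-trig O-acylation with loss of methanol, made irreversible by pyranolate formation); as the delocalised diketonate the β,β-disubstituted enoate is a poor Michael acceptor, so the E-alkene is carried through.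

**Step 3**
Reactants: 5 ethyl (2E)-3-(4-hydroxy-5-methyl-6-oxo-6H-pyran-2-yl)but-2-enoate
Product: 6 ethyl (2E)-3-(4-methoxy-5-methyl-6-oxo-6H-pyran-2-yl)but-2-enoate
Conditions: Me2SO4 (1.3 equiv), K2CO3 (1.5 equiv), acetone, 56 °C
Reagents that add atoms: dimethyl sulfate, COS(=O)(=O)OC
Why: O-Methylation of the vinylogous acid with a hard electrophile; for 3-alkyl-4-hydroxy-2-pyranones K2CO3/Me2SO4 in acetone should alkylate the 4-oxygen preferentially to the 4-methoxy-2-pyranone, with the isomeric 2-methoxy-4-pyranone as the expected minor, separable by-product.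

**Step 4**
Reactants: 6 ethyl (2E)-3-(4-methoxy-5-methyl-6-oxo-6H-pyran-2-yl)but-2-enoate
Product: 7 (2E)-3-(4-methoxy-5-methyl-6-oxo-6H-pyran-2-yl)but-2-enoic acid
Conditions: Me3SnOH (5 equiv), ClCH2CH2Cl, 80 °C; 1 M HCl wash
Reagents that add atoms: trimethyltin hydroxide, C[Sn](C)(C)O
Why: Hydroxide-free ester hydrolysis with trimethyltin hydroxide (acyl–oxygen cleavage via the stannyl ester, released on acidic work-up), chosen because free hydroxide over the long time a β,β-disubstituted enoate needs would also attack the 4-methoxy-2-pyranone; the E geometry is not at risk under these non-basic conditions.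

**Step 5**
Reactants: 7 (2E)-3-(4-methoxy-5-methyl-6-oxo-6H-pyran-2-yl)but-2-enoic acid (2.2 equiv); 8 naphthalene-1,8-diol
Product: 9 naphthalene-1,8-diyl bis[(2E)-3-(4-methoxy-5-methyl-6-oxo-6H-pyran-2-yl)but-2-enoate]
Conditions: EDC·HCl (2.6 equiv), DMAP (0.4 equiv), CH2Cl2, 0 → 20 °C, dark
Reagents that add atoms: none
Why: Steglich esterification of both peri hydroxyl groups of the template; the carbodiimide/DMAP protocol avoids acid chloride/amine conditions, under which β-methyl enoyl chlorides deconjugate through vinylketenes, so both E-alkenes should be kept.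

**Step 6**
Reactants: 9 naphthalene-1,8-diyl bis[(2E)-3-(4-methoxy-5-methyl-6-oxo-6H-pyran-2-yl)but-2-enoate]
Product: 10 naphthalene-1,8-diyl (1R,2S,3R,4S)-3,4-bis(4-methoxy-5-methyl-6-oxo-6H-pyran-2-yl)-3,4-dimethylcyclobutane-1,2-dicarboxylate (meso cyclic diester; cyclobutane cis-fused to a nine-membered dilactone ring across the peri positions; both pyranones on the face opposite to the ester carbons)
Conditions: hν (365 nm LED), neat crystalline film of 9 between borosilicate plates, 20 °C, N2
Reagents that add atoms: none
Why: In 9 the two peri oxygens (about 2.5 Å apart) force both enoate arms out of the naphthalene plane into a parallel, in-register stack with the Cα=Cβ bonds within topochemical reach (about 3.5–4 Å), so that excitation of the 6-alkenyl-4-methoxy-2-pyranone chromophore at 365 nm should lead to a suprafacial [2+2] photocycloaddition that forms the Cα–Cα' bond (C1–C2) and the Cβ–Cβ' bond (C3–C4, between the two quaternary carbons) in one event. The closest known reaction type is the solid-state photodimerisation of naphthalene-1,8-diyl dicinnamates to β-truxinates, and the cis-syn cyclobutane dimer of thymine shows that two methyl-bearing quaternary carbons can be joined in this way. The cyclobutane closes by this [2+2] addition, and the nine-membered cyclic diester ring closes passively through the same Cα–Cα' bond, which the short template can only span as a cis-1,2-diester, so C1 and C2 must be cis. C3 and C4 are set by the retained E geometry of each arm (CH3 cis and pyranone trans to the neighbouring ester carbon) and by the face-to-face stack, which gives the mirror-symmetric syn dimer with both pyranones on one face and both CH3 groups on the face of the esters. The step needs head-to-head regiochemistry, syn facial selectivity, no E/Z leakage and reaction at the exocyclic alkene instead of the pyranone C5=C6 bond: the template fixes the first two, the lattice suppresses isomerisation, and the exocyclic alkenes lie closest to the tether while addition there leaves the cyclic conjugation of both pyranones intact. The 6-alkyl-pyranone of the product no longer absorbs at 365 nm, which should protect 10 from cycloreversion and from pyranone photochemistry.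

**Step 7**
Reactants: 10 naphthalene-1,8-diyl (1R,2S,3R,4S)-3,4-bis(4-methoxy-5-methyl-6-oxo-6H-pyran-2-yl)-3,4-dimethylcyclobutane-1,2-dicarboxylate
Product: 11 (1R,2S,3R,4S)-3,4-bis(4-methoxy-5-methyl-6-oxo-6H-pyran-2-yl)-3,4-dimethylcyclobutane-1,2-dicarboxylic acid
Conditions: LiOH·H2O (2.5 equiv), THF–H2O (3:1), 0 °C; 1 M HCl to pH 2
Reagents that add atoms: lithium hydroxide, [Li+].[OH-]
Why: Saponification of an aryl (naphthyl) diester, which is orders of magnitude faster than hydroxide attack on the vinylogous-carbonate carbonyls of the 4-methoxy-2-pyranones or α-deprotonation, so that at 0 °C the template should be released with the cis (meso) configuration at C1/C2 kept, each carboxylate being non-enolisable once formed.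

**Compound list**
1 | methyl 2-methyl-3-oxobutanoate (racemic) | CC(=O)C(C)C(=O)OC | starting material
2 | ethyl (2E)-3-methyl-4-oxobut-2-enoate | CCOC(=O)/C=C(\C)C=O | starting material
3 | 1-ethyl 8-methyl (2E)-4-hydroxy-3,7-dimethyl-6-oxooct-2-enedioate (mixture of diastereomers) | CCOC(=O)/C=C(\C)C(O)CC(=O)C(C)C(=O)OC | intermediate
4 | 1-ethyl 8-methyl (2E)-3,7-dimethyl-4,6-dioxooct-2-enedioate (not isolated) | CCOC(=O)/C=C(\C)C(=O)CC(=O)C(C)C(=O)OC | intermediate
5 | ethyl (2E)-3-(4-hydroxy-5-methyl-6-oxo-6H-pyran-2-yl)but-2-enoate | CCOC(=O)/C=C(\C)c1cc(O)c(C)c(=O)o1 | intermediate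
6 | ethyl (2E)-3-(4-methoxy-5-methyl-6-oxo-6H-pyran-2-yl)but-2-enoate | CCOC(=O)/C=C(\C)c1cc(OC)c(C)c(=O)o1 | intermediate
7 | (2E)-3-(4-methoxy-5-methyl-6-oxo-6H-pyran-2-yl)but-2-enoic acid | OC(=O)/C=C(\C)c1cc(OC)c(C)c(=O)o1 | intermediate
8 | naphthalene-1,8-diol | Oc1cccc2cccc(O)c12 | starting material
9 | naphthalene-1,8-diyl bis[(2E)-3-(4-methoxy-5-methyl-6-oxo-6H-pyran-2-yl)but-2-enoate] | COc1cc(/C(C)=C/C(=O)Oc2cccc3cccc(OC(=O)/C=C(\C)c4cc(OC)c(C)c(=O)o4)c23)oc(=O)c1C | intermediate
10 | naphthalene-1,8-diyl (1R,2S,3R,4S)-3,4-bis(4-methoxy-5-methyl-6-oxo-6H-pyran-2-yl)-3,4-dimethylcyclobutane-1,2-dicarboxylate (meso cyclic diester) | COc1cc([C@@]2(C)[C@@H]3C(=O)Oc4cccc5cccc(OC(=O)[C@@H]3[C@@]2(C)c2cc(OC)c(C)c(=O)o2)c45)oc(=O)c1C | intermediate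
11 | (1R,2S,3R,4S)-3,4-bis(4-methoxy-5-methyl-6-oxo-6H-pyran-2-yl)-3,4-dimethylcyclobutane-1,2-dicarboxylic acid (meso) | COc1cc([C@@]2(C)[C@H](C(=O)O)[C@H](C(=O)O)[C@@]2(C)c2cc(OC)c(C)c(=O)o2)oc(=O)c1C | target

**Count and risks**
Total step count: 7. Longest linear sequence: 7 steps (1 and 2 to 11; 8 is purchased).

Steps most likely to fail:

1. Step 6. The packing of 9 may hold the methyl-bearing β-carbons too far apart or twist the pyranones out of the stack, so that the crystal is photostable. Light-induced softening may also allow E/Z isomerisation or closure onto a pyranone C5=C6 bond. The fallback sets out from 7 and comes back at 11. The covalent template would be replaced by a host: 7 would be taken up pairwise in cucurbit[8]uril (0.5 equiv) in water and irradiated at 365 nm. This host is known to give the syn head-to-head dimer of trans-cinnamic acids. Extraction of the guest would deliver 11 directly, with steps 5 and 7 skipped; no new covalent compound arises (F0).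

2. Step 7. After the first, fast aryl ester cleavage the second one is slower. Hydroxide may then add to a 4-methoxy-2-pyranone (ring opening or loss of the methyl ether) or epimerise the α-CH of the remaining aryl ester. The fallback sets out from 10 and comes back at 11. A hydroxide-free cleavage in two stages would be used: amine-catalysed methanolysis (MeOH, Et3N, DMAP cat., 40 °C) to dimethyl (1R,2S,3R,4S)-3,4-bis(4-methoxy-5-methyl-6-oxo-6H-pyran-2-yl)-3,4-dimethylcyclobutane-1,2-dicarboxylate F4, then Me3SnOH in ClCH2CH2Cl at 80 °C to 11.

3. Step 4. The deactivated β,β-disubstituted ethyl enoate may hydrolyse so slowly that, at the temperature needed, the tin hydroxide begins to open the pyranone lactone. The fallback sets out from 5 and comes back at 7. The ester would be cleaved one stage earlier, where hydroxide is harmless because the ring is protected as its own 4-olate: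
 - LiOH in THF–H2O would give (2E)-3-(4-hydroxy-5-methyl-6-oxo-6H-pyran-2-yl)but-2-enoic acid F1.
 - The more nucleophilic carboxylate would be alkylated selectively (allyl bromide, KHCO3, DMF) to prop-2-en-1-yl (2E)-3-(4-hydroxy-5-methyl-6-oxo-6H-pyran-2-yl)but-2-enoate F2.
 - O-Methylation as in step 3 would give prop-2-en-1-yl (2E)-3-(4-methoxy-5-methyl-6-oxo-6H-pyran-2-yl)but-2-enoate F3.
 - Pd(PPh3)4 (zerovalent palladium, catalytic) with morpholine in THF would remove the allyl group to give 7.

**Further compounds**
F0 | step 6 | none | none
F1 | step 4 | (2E)-3-(4-hydroxy-5-methyl-6-oxo-6H-pyran-2-yl)but-2-enoic acid | OC(=O)/C=C(\C)c1cc(O)c(C)c(=O)o1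
F2 | step 4 | prop-2-en-1-yl (2E)-3-(4-hydroxy-5-methyl-6-oxo-6H-pyran-2-yl)but-2-enoate | C=CCOC(=O)/C=C(\C)c1cc(O)c(C)c(=O)o1
F3 | step 4 | prop-2-en-1-yl (2E)-3-(4-methoxy-5-methyl-6-oxo-6H-pyran-2-yl)but-2-enoate | C=CCOC(=O)/C=C(\C)c1cc(OC)c(C)c(=O)o1
F4 | step 7 | dimethyl (1R,2S,3R,4S)-3,4-bis(4-methoxy-5-methyl-6-oxo-6H-pyran-2-yl)-3,4-dimethylcyclobutane-1,2-dicarboxylate | COc1cc([C@@]2(C)[C@H](C(=O)OC)[C@H](C(=O)OC)[C@@]2(C)c2cc(OC)c(C)c(=O)o2)oc(=O)c1C
A1 | direct plan | all-cis 4,7-dimethyl-5,6-bis(trimethylsilyloxy)-3a,4,7,7a-tetrahydro-2-benzofuran-1,3-dione | O=C1OC(=O)[C@@H]2[C@H]1[C@H](C)C(O[Si](C)(C)C)=C(O[Si](C)(C)C)[C@@H]2C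
A2 | direct plan | meso 3,6-dibromo-3,6-dimethyl-4,5-dioxocyclohexane-1,2-dicarboxylic acid | OC(=O)[C@@H]1[C@H](C(=O)O)[C@@](C)(Br)C(=O)C(=O)[C@@]1(C)Br
A3 | direct plan | (1R,2S,3R,4S)-3,4-dimethyl-3,4-bis[(2,2,2-trifluoroethoxy)carbonyl]cyclobutane-1,2-dicarboxylic acid | O=C(OCC(F)(F)F)[C@@]1(C)[C@H](C(=O)O)[C@H](C(=O)O)[C@@]1(C)C(=O)OCC(F)(F)F
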